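The target is the head-to-tail dimer of a 6-vinyl-7-methoxy-2,2-dimethyl-2H-chromene, so one chromene serves both halves; nickel-catalysed asymmetric hydrovinylation sets the S centre and cross-metathesis joins the halves. Everything rests on closing the pyran ring between C2 and C3. The key step exploits the O1–C2(CH3)2–C3=C4 edge of the chromene: C2 with its two methyl groups is an isopropyl ether methine in disguise and C3=C4 an ethynyl group. Platinum-catalysed 1,5-hydride transfer from that methine to the aryl-bound alkyne carbon, then collapse of the oxocarbenium/alkenylplatinum pair, forges C2–C3 and the quaternary carbon in one redox-neutral isomerisation of an ortho-ethynylaryl isopropyl ether. The C7 methoxy group, para to C4a, steers the hydride to C4.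

Key step: step 3

Remark: the stereocentre is S (aryl > alkenyl > methyl > H); compound 7 carries the same descriptor because these priorities do not change in step 6.

Step 1
Reactants: 1 5-bromo-2-hydroxy-4-methoxybenzaldehyde
Product: 2 5-bromo-4-methoxy-2-(propan-2-yloxy)benzaldehyde
Conditions: 2-bromopropane, K2CO3, DMF, 70 °C
Reagents that add atoms: 2-bromopropane, CC(C)Br
Why: Williamson ether synthesis, in which the phenoxide formed by K2CO3 should displace bromide from the secondary halide in a dipolar aprotic solvent while the aldehyde and the aryl bromide stay untouched.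

Step 2
Reactants: 2 5-bromo-4-methoxy-2-(propan-2-yloxy)benzaldehyde
Product: 3 1-bromo-5-ethynyl-2-methoxy-4-(propan-2-yloxy)benzene
Conditions: dimethyl (1-diazo-2-oxopropyl)phosphonate, K2CO3, MeOH, 0 °C to rt
Reagents that add atoms: dimethyl (1-diazo-2-oxopropyl)phosphonate, COP(=O)(OC)C(=[N+]=[N-])C(C)=O
Why: Seyferth–Gilbert homologation in its Ohira–Bestmann form, which should turn the aryl aldehyde into the terminal alkyne under mild carbonate conditions that leave the aryl bromide and both ethers intact.

Step 3
Reactants: 3 1-bromo-5-ethynyl-2-methoxy-4-(propan-2-yloxy)benzene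
Product: 5 6-bromo-7-methoxy-2,2-dimethyl-2H-chromene, via oxocarbenium alkenylplatinate zwitterion 4 (not isolated)
Conditions: PtI4 (10 mol %), MeCN, 4 Å molecular sieves, 100 °C (sealed tube)
Reagents that add atoms: none
Why: Proposed new method: PtI4 activates the terminal alkyne of 3 and the isopropoxy methine hydride migrates through a six-membered 1,5-transition state to the aryl-bound alkyne carbon (future C4), which gives the dimethyl-substituted aryloxocarbenium/cis-alkenylplatinate zwitterion 4. The platinum-bearing alkenyl carbon then adds to the oxocarbenium carbon in a 6-endo-trig closure of the pyran ring that forms the C2–C3 bond and the quaternary C2, and loss of the metal leaves the C3=C4 double bond and returns the catalyst. The closest known reaction types are the PtI4-catalysed hydride-transfer cyclisation of ether α-C–H bonds onto tethered terminal alkynes and the Lewis-acid hydride-transfer cyclisation of ortho-vinylaryl alkyl ethers to dihydrobenzopyrans; the combination on an ortho-ethynylaryl ether is the untested part. No stereocentre is formed. The step needs hydride transfer to C4 to outrun 5-endo attack of the ether oxygen on the terminal alkyne carbon and alkyne hydration: the methoxy group para to the alkyne-bearing carbon makes C4 the electrophilic end, the tertiary C–H leads to a doubly methyl-stabilised oxocarbenium ion, the isopropoxy group is the only C–H donor ortho to the alkyne, and water is excluded.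

Step 4
Reactants: 5 6-bromo-7-methoxy-2,2-dimethyl-2H-chromene
Product: 6 7-methoxy-2,2-dimethyl-6-vinyl-2H-chromene
Conditions: vinylboronic acid pinacol ester, Pd(dppf)Cl2 (3 mol %), K2CO3, 1,4-dioxane/H2O, 85 °C
Reagents that add atoms: 4,4,5,5-tetramethyl-2-vinyl-1,3,2-dioxaborolane, C=CB1OC(C)(C)C(C)(C)O1
Why: Suzuki–Miyaura coupling of an electron-rich aryl bromide with a vinylboronate, which should proceed cleanly because the chromene double bond and the ethers are inert to zerovalent palladium under these conditions.

Step 5
Reactants: 6 7-methoxy-2,2-dimethyl-6-vinyl-2H-chromene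
Product: 7 (S)-6-(but-3-en-2-yl)-7-methoxy-2,2-dimethyl-2H-chromene
Conditions: ethylene (1 atm), [Ni(η3-C3H5)Br]2 (1 mol %), binaphthol-derived phosphoramidite of bis(1-phenylethyl)amine (isomer chosen to deliver the S product), Na[B(3,5-(CF3)2C6H3)4], CH2Cl2, −70 °C
Reagents that add atoms: ethene, C=C
Why: Nickel-catalysed asymmetric hydrovinylation of a vinylarene, in which the cationic nickel hydride should add Markovnikov to the vinyl group to give an η3-benzyl nickel species, ethylene should insert at the benzylic carbon on the face dictated by the chiral phosphoramidite (setting S), and β-hydride elimination should release the 3-aryl-but-1-ene, the hindered internal chromene alkene being unreactive at this temperature.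

Step 6
Reactants: 7 (S)-6-(but-3-en-2-yl)-7-methoxy-2,2-dimethyl-2H-chromene; 6 7-methoxy-2,2-dimethyl-6-vinyl-2H-chromene (3 equiv)
Product: 8 (S,E)-6,6'-(but-1-ene-1,3-diyl)bis(7-methoxy-2,2-dimethyl-2H-chromene), CNP0212142.1
Conditions: second-generation Hoveyda–Grubbs catalyst (5 mol %), 1,4-benzoquinone (10 mol %), CH2Cl2, 40 °C
Reagents that add atoms: none
Why: Olefin cross-metathesis between a styrene and an allylically branched terminal alkene, which should give the thermodynamically preferred E styrenyl alkene with loss of ethene, leave the stereocentre untouched (benzoquinone suppresses ruthenium hydride double-bond migration) and spare the chromene ring alkenes, which are shielded by the adjacent gem-dimethyl carbon.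

Compound list
1 | 5-bromo-2-hydroxy-4-methoxybenzaldehyde | COc1cc(O)c(C=O)cc1Br | starting material
2 | 5-bromo-4-methoxy-2-(propan-2-yloxy)benzaldehyde | COc1cc(OC(C)C)c(C=O)cc1Br | intermediate
3 | 1-bromo-5-ethynyl-2-methoxy-4-(propan-2-yloxy)benzene | COc1cc(OC(C)C)c(C#C)cc1Br | intermediate
4 | oxocarbenium alkenylplatinate zwitterion (aryl-O+=CMe2 with a cis 2-platinavinyl group ortho to it) | COc1cc([O+]=C(C)C)c(/C=C\[Pt-](I)(I)(I)I)cc1Br | intermediate (not isolated)
5 | 6-bromo-7-methoxy-2,2-dimethyl-2H-chromene | COc1cc2OC(C)(C)C=Cc2cc1Br | intermediate
6 | 7-methoxy-2,2-dimethyl-6-vinyl-2H-chromene | COc1cc2OC(C)(C)C=Cc2cc1C=C | intermediate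
7 | (S)-6-(but-3-en-2-yl)-7-methoxy-2,2-dimethyl-2H-chromene | C=C[C@H](C)c1cc2c(cc1OC)OC(C)(C)C=C2 | intermediate
8 | (S,E)-6,6'-(but-1-ene-1,3-diyl)bis(7-methoxy-2,2-dimethyl-2H-chromene), CNP0212142.1 | COc1cc2c(cc1/C=C/[C@H](C)c1cc3c(cc1OC)OC(C)(C)C=C3)C=CC(C)(C)O2 | target

Total step count: 6
Longest linear sequence: 6 steps (1 to 8 through steps 1–6; compound 6 enters twice, in steps 5 and 6)

Steps most likely to fail

Step 3 (Proposed new method). Oxyplatination of the alkyne by the ether oxygen with loss of the isopropyl group, or hydration and oligomerisation of the electron-rich arylalkyne, may outrun the hydride transfer. The acid-sensitive chromene may also degrade at the reaction temperature. The fallback sets out from 2 and comes back at 5, and it still closes the ring at C2–C3 with known chemistry. Wittig reaction of 2 with (triphenylphosphoranylidene)acetaldehyde (toluene, 80 °C) should give (E)-3-[5-bromo-4-methoxy-2-(propan-2-yloxy)phenyl]prop-2-enal F1. BF3·OEt2 in CH2Cl2 (or Sc(OTf)3 in 1,2-dichloroethane at 60 °C) should then trigger the known hydride-transfer cyclisation of ortho-vinylaryl alkyl ethers: hydride passes from the isopropoxy methine to the β-carbon and the boron enolate closes on the oxocarbenium ion. This should give racemic 6-bromo-7-methoxy-2,2-dimethylchromane-3-carbaldehyde F2. Rhodium-catalysed transfer dehydroformylation ([Rh(cod)(OMe)]2, Xantphos, 3-methoxybenzoic acid, norbornadiene, THF, 80 °C) should remove the formyl group together with a C4 hydrogen, the only β-hydrogens since C2 is quaternary, and deliver 5.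

Step 5. Facial control may be insufficient with the ortho-methoxy vinylarene, the product may isomerise to the conjugated 2-arylbut-2-ene, or hydrovinylation may also occur at the chromene double bond. The fallback sets out from 6 and comes back at 7. Cross-metathesis of 6 with (Z)-1,4-dichlorobut-2-ene (second-generation Hoveyda–Grubbs catalyst, CH2Cl2, 40 °C) should give (E)-6-(3-chloroprop-1-en-1-yl)-7-methoxy-2,2-dimethyl-2H-chromene F3, used without storage. Copper-catalysed enantioselective SN2′ allylic alkylation with MeMgBr (CuBr·SMe2 as the monovalent copper source, chiral phosphoramidite or ferrocenyl diphosphine ligand, CH2Cl2, −78 °C) should then place the methyl group at the benzylic carbon and give 7.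

Step 6. Slow turnover at the allylically branched alkene, homodimerisation of 6 to an unreactive stilbene, or double-bond migration by ruthenium hydrides that erodes the stereocentre. The fallback sets out from 7 and 5 and comes back at 8. Mizoroki–Heck coupling of the terminal alkene of 7 with aryl bromide 5 (Pd(OAc)2, Bu4NBr, NaHCO3, DMF, 80 °C) should form the same E styrenyl bond by arylation instead of alkylidene exchange; no compound outside the list is made (F0).

Further compounds
F1 | step 3 | (E)-3-[5-bromo-4-methoxy-2-(propan-2-yloxy)phenyl]prop-2-enal | COc1cc(OC(C)C)c(/C=C/C=O)cc1Br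
F2 | step 3 | 6-bromo-7-methoxy-2,2-dimethylchromane-3-carbaldehyde (racemic) | COc1cc2OC(C)(C)C(C=O)Cc2cc1Br
F3 | step 5 | (E)-6-(3-chloroprop-1-en-1-yl)-7-methoxy-2,2-dimethyl-2H-chromene | COc1cc2OC(C)(C)C=Cc2cc1/C=C/CCl
F0 | step 6 | none | none
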